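The easy step is to count the X: J and Z draw on one charge of it.

    J + X ⇌ J.X (K1 = 2.7 L mol⁻¹, k1 = 0.051 L mol⁻¹ s⁻¹)
    Z + X → Z.X (k2 = 0.49 L mol⁻¹ s⁻¹)

J 0.71 M; X 0.781 M; Z 0.710 M; time 15 min

- the reaction counts as stopped when no species that holds the J changes by six tenths of a point or more over the second half of the time
- run time (flask): 15 min

- at 15 min, what has stopped the reaction, if anything has (all of J has reacted / it is still moving / forward and back rates have come level / X has run out first)
- part of the J gone at 15 min
- the J.X standing at 15 min, as a percentage of the J charged

- My bench rule: the faster substrate takes its charge of X first, and the slower one gets what is over. At the start X goes to Z 9.6 times as fast as to J, counting the forward rate of step 1 alone.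
- 10.0% of the J charge is what I call the spare X: the X charged less the Z charged, as a fraction of the J charged. In this flask J and Z together want more X than is charged, so X is the limiting reagent, and the rule puts J.X at that fraction.
- Counting turnovers tests the order of events. J.X falls apart with a half-life of 0.612 min, and the 15 min hold 24.5 of these, so X that J takes early is offered back many times, and I expect step 1 to have come level.
- The rule ends where J.X stops holding the spare X. At balance, J.X over free X is K1 times the free J, at most 1.92 here, which is no large ratio.
- Let y be J.X as a fraction of the J charged, and let me count each Z as holding one X. Then y over (spare X minus y) equals 1.92 times (one minus y), which gives 6.42%. J has no other product, so conv is the same.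
- The forecast gives forward and back rates have come level, with conv 6.4% and y_P 6.4%: "the J side has reached equilibrium".
- The flask gives forward and back rates have come level, with conv 6.42% and y_P 6.42%.
- In this flask the relaxation half-life of step 1 at the asked time, 0.214 min, is short against the 15 min, and its backward turnover is 95% of the forward one. Free X, 3.3% of its own charge, is 3.58% of the J charge, and with J.X it makes up the spare X. The y_P answer of this flask has moved by 5 points with X charged at 0.723 M or 0.839 M, the other charges and the time held. A neighbour flask charged with 2.0 M of X has a spare X of 182%, the same reckoning gives 68.5%, and J.X in that flask stands at 68.5%.

Its constants are those of an exercise; what happens was integrated by code.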